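Which species holds most of the substrate after 50 min in Sunday's and Wednesday's flasks, and how much of it?

| flask | substrate | catalyst | remark | time |
|---|---|---|---|---|
| green | 0.30 M | 2.5 mol% | run made earlier |  |
| teal | 0.10 M | 2.5 mol% | run made earlier |  |
| Sunday's | 0.20 M | 2.5 mol% |  | 50 min |
| Wednesday's | 0.20 M | 5 mol% |  | 50 min |

- green (time / min: substrate / %, target / %, intermediate / %): 3.00: 26.3, 1.5, 65.9; 6.00: 8.6, 3.1, 79.6; 8.00: 2.9, 6.5, 83.4; 12.0: 0.6, 9.0, 84.3; 15.0: 1.3, 11.6, 80.1; 20.0: 1.4, 15.3, 76.8
- teal (time / min: substrate / %, target / %, intermediate / %): 1.33: 56.3, 0, 41.1; 2.50: 33.6, 0, 62.3; 4.00: 18.4, 1.5, 78.0; 6.00: 8.3, 1.5, 87.4; 10.0: 2.2, 1.0, 95.0; 20.0: 0, 5.6, 92.0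

(readings scatter by 1 percentage point)



1. which of these there is most of at the end, counted by the substrate in it, Sunday's (intermediate / target / substrate)
2. which of these there is most of at the end, counted by the substrate in it, Wednesday's (intermediate / target / substrate)
3. final amount of the leader among these, as a percentage of the substrate charged, in Sunday's
4. final amount of the leader among these, as a percentage of the substrate charged, in Wednesday's

I read the flask as a ladder of rates, and the concentration I watch on it is that of the catalyst, c, the substrate concentration times the loading.

1. First rung: the substrate. The teal run keeps 18.4% of it after 4.00 min, so I read a first-order constant of 0.423 /min and a mean life τ of 2.36 min.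

2. Same rung: a loss. At 20.0 min, the green run lacks 6.50% of its charge and the teal run 2.40%. At the middle concentration I take their mean, 4.45%, in both new flasks.

3. Last rung: intermediate to target. I count the intermediate as born at τ and call its pseudo-first-order constant λ = ln(1 + target/intermediate)/(t − τ). The readings at 20.0 min give 0.0103 /min for the green run and 0.00335 /min for the teal run. With c at 0.00750 M and 0.00250 M, the mean of λ/c is the turnover constant K, 1.36 /M/min. Both runs share one loading, so first order in catalyst is my assumption.

4. Reckoning. Sunday's flask has c = 0.00500 M and Wednesday's 0.0100 M. Since τ is short against 1/(Kc), the rungs separate, and I expect intermediate at 69.2% on Sunday's and 50.1% on Wednesday's. Wednesday's target comes to 45.5%, so intermediate leads there narrowly.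

The forecast, reasoning “That suggests second order in intermediate”, names intermediate on Sunday's at 70% and intermediate on Wednesday's at 56%, which is higher than my Wednesday figure.

Sunday's flask ends with intermediate at 69.1%, Wednesday's with intermediate at 50.7% and target at 43.4%.

catalyst + intermediate → catalyst + target (k = 1.30 /M/min); 2 substrate → self-condensation product (k = 0.130 /M/min); substrate → intermediate (k = 0.410 /min) In Wednesday's flask, 99% of the self-condensation turnover up to 50 min stands complete by 5.00 min, while the catalyst, still at 100% at 50.0 min, carries on turning intermediate into target. Starting from Wednesday's 70.2% intermediate at 25.0 min, K gives 50.0% at 50 min. From Wednesday's 50.7% at 50 min, it gives 8.65% at 3.0 h. Wednesday's flask, read then, holds 9.36% intermediate.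

The readings were computed with made-up constants, noise included.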